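**Retrosynthetic overview**

- Gnetumontanin B 26 ⇐ nonamethyl ether 25 ⇐ octamethyl ether 21, by C–H borylation at C6 of ring A and Suzuki coupling with a 4-methoxystyryl bromide; 21 ⇐ diacid 16 by twofold decarboxylative arylation at C3 and C3′.
- Feature used: in ring A (O1, C2, C3) and ring B (O1′, C2′, C3′; C7′ bonded to C2), C2 and C2′ are each a benzylic carbon bonded to a ring oxygen. Each is therefore the CH2 carbon of a benzyl aryl ether, one bond away from C3 or C3′.
- Key disconnection: C2–C3 and C2′–C3′, both made by rhodium carbene insertion into the two ArO–CH2–Ar′ C–H bonds of bis(diazo ester) 13. Both dihydrofuran rings close in this one step, in either order.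
- 13 ⇐ bis(arylacetate) 12 ⇐ a single arylacetate 7, used as such for ring A and after ortho-formylation for ring B, joined with 2,4-dimethoxybenzyl alcohol by two Mitsunobu etherifications; 7 comes from 3-methoxyphenol by directed ortho-metalation.
- The esters at C3 and C3′ are placeholders: as planar radicals they take the 3,5-dimethoxyphenyl groups trans to the aryl groups at C2 and C2′.

Key step: step 10

Note on stereochemistry: the enantiomer of Rh2(PTTL)4 that gives the (2S,2′S) sense of insertion with this benzyl ether is fixed in a first screen, and the route is written for it.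

Remark on the twofold steps 9 to 13: the two like groups react one after the other in either order, and these half-converted species are not numbered separately.

**Route**

Step 1
Reactants: 1 3-methoxyphenol
Product: 2 1-methoxy-3-(methoxymethoxy)benzene
Conditions: NaH, MOMCl, THF, 0 °C → rt
Reagents that add atoms: chloromethyl methyl ether, COCCl
Why: Williamson O-alkylation of the sodium phenoxide installs the MOM ether, which then serves as the second ortho-directing group.

Step 2
Reactants: 2 1-methoxy-3-(methoxymethoxy)benzene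
Product: 4 2-bromo-1-methoxy-3-(methoxymethoxy)benzene, via aryllithium 3 (not isolated)
Conditions: n-BuLi, THF, 0 °C; then BrCCl2CCl2Br, −78 °C → rt
Reagents that add atoms: 1,2-dibromo-1,1,2,2-tetrachloroethane, BrC(Cl)(Cl)C(Cl)(Cl)Br
Why: Directed ortho-metalation, in which OMe and OMOM together direct lithiation to the carbon between them, followed by bromine transfer to the aryllithium.

Step 3
Reactants: 4 2-bromo-1-methoxy-3-(methoxymethoxy)benzene; 5 (2-tert-butoxy-2-oxoethyl)zinc chloride
Product: 6 tert-butyl 2-[2-methoxy-6-(methoxymethoxy)phenyl]acetate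
Conditions: Pd2(dba)3 (cat.), XPhos, THF, 65 °C
Reagents that add atoms: none
Why: Negishi-type palladium-catalysed α-arylation of a Reformatsky zinc enolate, which tolerates the di-ortho-substituted bromide and, being non-basic, leaves the MOM ether and the ester untouched.

Step 4
Reactants: 6 tert-butyl 2-[2-methoxy-6-(methoxymethoxy)phenyl]acetate
Product: 7 methyl 2-(2-hydroxy-6-methoxyphenyl)acetate
Conditions: HCl (1.25 M in MeOH), 60 °C; NaHCO3 before concentration
Reagents that add atoms: methanol, CO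
Why: Acidic methanolysis cleaves the MOM acetal and exchanges the tert-butyl ester for the methyl ester in one operation, and neutralising before concentration keeps the hydroxy ester from lactonising.

Step 5
Reactants: 7 methyl 2-(2-hydroxy-6-methoxyphenyl)acetate
Product: 8 methyl 2-(3-formyl-2-hydroxy-6-methoxyphenyl)acetate
Conditions: MgCl2 (anhydrous), Et3N, (CH2O)n, MeCN, reflux
Reagents that add atoms: paraformaldehyde (as formaldehyde), C=O
Why: Casnati–Skattebøl magnesium-mediated ortho-formylation delivers formaldehyde only to the one free carbon ortho to the phenol, and Et3N is too weak a base to enolise the arylacetate.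

Step 6
Reactants: 8 methyl 2-(3-formyl-2-hydroxy-6-methoxyphenyl)acetate; 9 (2,4-dimethoxyphenyl)methanol
Product: 10 methyl 2-{2-[(2,4-dimethoxyphenyl)methoxy]-3-formyl-6-methoxyphenyl}acetate
Conditions: PPh3, DIAD, THF, 0 °C → rt
Reagents that add atoms: none
Why: Mitsunobu etherification of the acidic salicylaldehyde OH with a primary benzylic alcohol under neutral conditions, which avoids the unstable 2,4-dimethoxybenzyl halide.

Step 7
Reactants: 10 methyl 2-{2-[(2,4-dimethoxyphenyl)methoxy]-3-formyl-6-methoxyphenyl}acetate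
Product: 11 methyl 2-{2-[(2,4-dimethoxyphenyl)methoxy]-3-(hydroxymethyl)-6-methoxyphenyl}acetate
Conditions: NaBH4, MeOH/THF, 0 °C
Reagents that add atoms: none
Why: Chemoselective borohydride reduction of the aldehyde in the presence of the methyl ester.

Step 8
Reactants: 11 methyl 2-{2-[(2,4-dimethoxyphenyl)methoxy]-3-(hydroxymethyl)-6-methoxyphenyl}acetate; 7 methyl 2-(2-hydroxy-6-methoxyphenyl)acetate
Product: 12 methyl 2-{2-[(2,4-dimethoxyphenyl)methoxy]-6-methoxy-3-{[3-methoxy-2-(2-methoxy-2-oxoethyl)phenoxy]methyl}phenyl}acetate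
Conditions: PPh3, DIAD, THF, 0 °C → rt
Reagents that add atoms: none
Why: A second Mitsunobu etherification joins the ring-A phenol to the ring-B benzylic alcohol without passing through the very labile electron-rich benzyl halide.

Step 9
Reactants: 12 the bis(arylacetate)
Product: 13 methyl 2-diazo-2-{2-[(2,4-dimethoxyphenyl)methoxy]-3-{[2-(1-diazo-2-methoxy-2-oxoethyl)-3-methoxyphenoxy]methyl}-6-methoxyphenyl}acetate
Conditions: p-ABSA, DBU, MeCN, 0 °C → rt, dark
Reagents that add atoms: 4-acetamidobenzenesulfonyl azide, CC(=O)Nc1ccc(cc1)S(=O)(=O)N=[N+]=[N-]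
Why: Regitz diazo transfer to both arylacetate methylene groups, the standard entry to aryldiazoacetates.

Step 10
Reactants: 13 the bis(α-diazo ester)
Product: 14 methyl (2S,3R)-2-[(2S,3R)-2-(2,4-dimethoxyphenyl)-4-methoxy-3-(methoxycarbonyl)-2,3-dihydro-1-benzofuran-7-yl]-4-methoxy-2,3-dihydro-1-benzofuran-3-carboxylate (cis at both rings)
Conditions: Rh2(PTTL)4 (dirhodium tetrakis[N-phthaloyl-tert-leucinate], 2 mol %) of the handedness that delivers the (2S,2′S) product, toluene, 4 Å MS, slow addition of 13, −60 → −20 °C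
Reagents that add atoms: none
Why: Rh2(PTTL)4 expels N2 from each diazo ester to give an electrophilic donor/acceptor rhodium carbene, which inserts into the neighbouring ArO–CH2–Ar′ C–H bond through a concerted, hydride-transfer-like three-centre transition state. The closest known reaction type is the enantioselective intramolecular C–H insertion of methyl 2-(2-benzyloxyphenyl)-2-diazoacetates under chiral dirhodium carboxylate catalysis, which gives cis-2-aryl-3-methoxycarbonyl-2,3-dihydrobenzofurans. Each dihydrofuran closes by a 1,5-insertion through a five-membered transition state (carbene carbon, two arene carbons, oxygen, benzylic carbon), forming C2–C3 in ring A and C2′–C3′ in ring B independently. C2 and C2′ are set by the catalyst, whose chiral pocket selects one of the two enantiotopic benzylic hydrogens, while C3 and C3′ come out cis to the new aryl group as the kinetic outcome of the compact transition state; since both sites are catalyst-controlled, a wrong insertion at one site should end up in a separable diastereomer. The step needs site selectivity for OCH2Ar over the other ortho substituent, OCH3, and the substrate secures it: the benzylic hydrogens are secondary, α to oxygen and on arenes carrying ortho and para alkoxy groups, whereas the methyl C–H bonds are primary. Slow addition at low temperature keeps the diazo concentration low and suppresses carbene dimerisation and azine formation.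

Step 11
Reactants: 14 the cis,cis diester
Product: 16 (2S,3S)-2-[(2S,3S)-3-carboxy-2-(2,4-dimethoxyphenyl)-4-methoxy-2,3-dihydro-1-benzofuran-7-yl]-4-methoxy-2,3-dihydro-1-benzofuran-3-carboxylic acid, via bis-trans diester 15 (not isolated)
Conditions: NaOMe (cat.), MeOH/THF, rt; then LiOH, H2O, 45 °C; 1 M HCl to pH 3–4, 0 °C
Reagents that add atoms: lithium hydroxide, [Li+].[OH-]
Why: Base-mediated epimerisation of the enolisable C3 and C3′ to the trans esters followed by saponification; C2 and C2′ are untouched because ring-opening by β-elimination of the phenoxide (a reverse 5-endo closure) is stereoelectronically disfavoured.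

Step 12
Reactants: 16 the diacid
Product: 17 bis(1,3-dioxoisoindolin-2-yl) (2S,3S)-2-[(2S,3S)-3-carboxylato-2-(2,4-dimethoxyphenyl)-4-methoxy-2,3-dihydro-1-benzofuran-7-yl]-4-methoxy-2,3-dihydro-1-benzofuran-3-carboxylate (bis N-hydroxyphthalimide ester)
Conditions: N-hydroxyphthalimide, DIC, DMAP (cat.), CH2Cl2, rt
Reagents that add atoms: N-hydroxyphthalimide, O=C1c2ccccc2C(=O)N1O
Why: Carbodiimide (Steglich-type) esterification converts both acids into redox-active esters.

Step 13
Reactants: 17 the bis(redox-active ester); 18 1-bromo-3,5-dimethoxybenzene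
Product: 21 (2S,3S)-2-[(2S,3S)-2-(2,4-dimethoxyphenyl)-3-(3,5-dimethoxyphenyl)-4-methoxy-2,3-dihydro-1-benzofuran-7-yl]-3-(3,5-dimethoxyphenyl)-4-methoxy-2,3-dihydro-1-benzofuran, via arylmagnesium bromide 19 (not isolated), via arylzinc chloride 20 (not isolated)
Conditions: 18, Mg, LiCl, THF, rt; ZnCl2; then 17, NiCl2·glyme (cat.), 4,4′-di-tert-butyl-2,2′-bipyridine, THF/DMF, rt
Reagents that add atoms: none
Why: Nickel-catalysed decarboxylative Negishi arylation of redox-active esters: electron transfer from low-valent nickel fragments each ester to CO2, phthalimide anion and a planar benzylic radical at C3 or C3′, which is captured by aryl-nickel and forms the C–aryl bond on the face anti to the adjacent C2 or C2′ aryl group, giving the trans rings.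

Step 14
Reactants: 21 the octamethyl ether
Product: 22 2-{(2S,3S)-2-[(2S,3S)-2-(2,4-dimethoxyphenyl)-3-(3,5-dimethoxyphenyl)-4-methoxy-2,3-dihydro-1-benzofuran-7-yl]-3-(3,5-dimethoxyphenyl)-4-methoxy-2,3-dihydro-1-benzofuran-6-yl}-4,4,5,5-tetramethyl-1,3,2-dioxaborolane
Conditions: [Ir(OMe)(cod)]2 (cat.), 4,4′-di-tert-butyl-2,2′-bipyridine, B2pin2, THF, 80 °C
Reagents that add atoms: bis(pinacolato)diboron, CC1(C)OB(OC1(C)C)B1OC(C)(C)C(C)(C)O1
Why: Iridium-catalysed C–H borylation is sterically controlled, and C6–H of ring A, meta to both ring oxygens, is the only aromatic C–H in 21 with no ortho substituent.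

Step 15
Reactants: 23 (E)-4-methoxycinnamic acid
Product: 24 1-[(E)-2-bromoethenyl]-4-methoxybenzene
Conditions: NBS, LiOAc (cat.), MeCN/H2O, rt
Reagents that add atoms: N-bromosuccinimide, O=C1CCC(=O)N1Br
Why: Catalytic Hunsdiecker bromodecarboxylation of an electron-rich cinnamic acid, which gives the (E)-β-bromostyrene.

Step 16
Reactants: 22 the C6 boronate; 24 1-[(E)-2-bromoethenyl]-4-methoxybenzene
Product: 25 gnetumontanin B nonamethyl ether, (2S,3S)-2-[(2S,3S)-2-(2,4-dimethoxyphenyl)-3-(3,5-dimethoxyphenyl)-4-methoxy-2,3-dihydro-1-benzofuran-7-yl]-3-(3,5-dimethoxyphenyl)-4-methoxy-6-[(E)-2-(4-methoxyphenyl)ethenyl]-2,3-dihydro-1-benzofuran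
Conditions: Pd(dppf)Cl2 (cat.), K3PO4, 1,4-dioxane/H2O, 80 °C
Reagents that add atoms: none
Why: Suzuki–Miyaura coupling of the aryl boronate with the alkenyl bromide proceeds with retention of the (E) geometry.

Step 17
Reactants: 25 the nonamethyl ether
Product: 26 gnetumontanin B, (2S,3S)-2-[(2S,3S)-2-(2,4-dihydroxyphenyl)-3-(3,5-dihydroxyphenyl)-4-hydroxy-2,3-dihydro-1-benzofuran-7-yl]-3-(3,5-dihydroxyphenyl)-6-[(E)-2-(4-hydroxyphenyl)ethenyl]-2,3-dihydro-1-benzofuran-4-ol
Conditions: BBr3, CH2Cl2, −78 °C → rt; MeOH then aq. NaHCO3 at −78 °C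
Reagents that add atoms: none
Why: Lewis-acid cleavage of all nine aryl methyl ethers by BBr3, the usual last step for permethylated stilbene oligomers; any reversible opening of a dihydrofuran at C2–O should reclose to the favoured trans ring because C3 and C3′ are fixed.

**Compound list**

1 | 3-methoxyphenol | COc1cccc(O)c1 | starting material
2 | 1-methoxy-3-(methoxymethoxy)benzene | COCOc1cccc(OC)c1 | intermediate
3 | [2-methoxy-6-(methoxymethoxy)phenyl]lithium | [Li]c1c(OC)cccc1OCOC | intermediate
4 | 2-bromo-1-methoxy-3-(methoxymethoxy)benzene | COCOc1cccc(OC)c1Br | intermediate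
5 | (2-tert-butoxy-2-oxoethyl)zinc chloride (commercial solution in Et2O) | CC(C)(C)OC(=O)C[Zn]Cl | starting material
6 | tert-butyl 2-[2-methoxy-6-(methoxymethoxy)phenyl]acetate | COCOc1cccc(OC)c1CC(=O)OC(C)(C)C | intermediate
7 | methyl 2-(2-hydroxy-6-methoxyphenyl)acetate | COC(=O)Cc1c(O)cccc1OC | intermediate
8 | methyl 2-(3-formyl-2-hydroxy-6-methoxyphenyl)acetate | COC(=O)Cc1c(O)c(C=O)ccc1OC | intermediate
9 | (2,4-dimethoxyphenyl)methanol | COc1ccc(CO)c(OC)c1 | starting material
10 | methyl 2-{2-[(2,4-dimethoxyphenyl)methoxy]-3-formyl-6-methoxyphenyl}acetate | COC(=O)Cc1c(OCc2ccc(OC)cc2OC)c(C=O)ccc1OC | intermediate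
11 | methyl 2-{2-[(2,4-dimethoxyphenyl)methoxy]-3-(hydroxymethyl)-6-methoxyphenyl}acetate | COC(=O)Cc1c(OCc2ccc(OC)cc2OC)c(CO)ccc1OC | intermediate
12 | bis(arylacetate) of the doubly benzyl-etherified rings A and B | COC(=O)Cc1c(OC)cccc1OCc1ccc(OC)c(CC(=O)OC)c1OCc1ccc(OC)cc1OC | intermediate
13 | bis(α-diazo ester), key-step precursor (achiral) | COC(=O)C(=[N+]=[N-])c1c(OC)cccc1OCc1ccc(OC)c(C(=[N+]=[N-])C(=O)OC)c1OCc1ccc(OC)cc1OC | intermediate
14 | cis,cis bis(dihydrobenzofuran) dimethyl ester (2S,3R,2′S,3′R), key-step product | c1cc(OC)c2c(c1)O[C@H](c1ccc(OC)c3c1O[C@H](c1ccc(OC)cc1OC)[C@@H]3C(=O)OC)[C@@H]2C(=O)OC | intermediate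
15 | trans,trans dimethyl ester (2S,3S,2′S,3′S) | c1cc(OC)c2c(c1)O[C@H](c1ccc(OC)c3c1O[C@H](c1ccc(OC)cc1OC)[C@H]3C(=O)OC)[C@H]2C(=O)OC | intermediate
16 | trans,trans diacid (2S,3S,2′S,3′S) | c1cc(OC)c2c(c1)O[C@H](c1ccc(OC)c3c1O[C@H](c1ccc(OC)cc1OC)[C@H]3C(=O)O)[C@H]2C(=O)O | intermediate
17 | bis(N-hydroxyphthalimide) ester of 16 | c1cc(OC)c2c(c1)O[C@H](c1ccc(OC)c3c1O[C@H](c1ccc(OC)cc1OC)[C@H]3C(=O)ON1C(=O)c4ccccc4C1=O)[C@H]2C(=O)ON1C(=O)c3ccccc3C1=O | intermediate
18 | 1-bromo-3,5-dimethoxybenzene | COc1cc(Br)cc(OC)c1 | starting material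
19 | (3,5-dimethoxyphenyl)magnesium bromide | COc1cc([Mg]Br)cc(OC)c1 | intermediate
20 | (3,5-dimethoxyphenyl)zinc chloride | COc1cc([Zn]Cl)cc(OC)c1 | intermediate
21 | octamethyl ether core (2S,3S,2′S,3′S), trans at both rings | c1cc(OC)c2c(c1)O[C@H](c1ccc(OC)c3c1O[C@H](c1ccc(OC)cc1OC)[C@H]3c1cc(OC)cc(OC)c1)[C@H]2c1cc(OC)cc(OC)c1 | intermediate
22 | ring-A C6 pinacol boronate of 21 | CC1(C)OB(OC1(C)C)c1cc(OC)c2c(c1)O[C@H](c1ccc(OC)c3c1O[C@H](c1ccc(OC)cc1OC)[C@H]3c1cc(OC)cc(OC)c1)[C@H]2c1cc(OC)cc(OC)c1 | intermediate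
23 | (E)-4-methoxycinnamic acid | COc1ccc(/C=C/C(=O)O)cc1 | starting material
24 | 1-[(E)-2-bromoethenyl]-4-methoxybenzene | COc1ccc(/C=C/Br)cc1 | intermediate
25 | gnetumontanin B nonamethyl ether | COc1ccc(/C=C/c2cc(OC)c3c(c2)O[C@H](c2ccc(OC)c4c2O[C@H](c2ccc(OC)cc2OC)[C@H]4c2cc(OC)cc(OC)c2)[C@H]3c2cc(OC)cc(OC)c2)cc1 | intermediate
26 | gnetumontanin B (2S,3S,2′S,3′S) | Oc1ccc(/C=C/c2cc(O)c3c(c2)O[C@H](c2ccc(O)c4c2O[C@H](c2ccc(O)cc2O)[C@H]4c2cc(O)cc(O)c2)[C@H]3c2cc(O)cc(O)c2)cc1 | target

**Step count**

Total: 17 steps. Longest linear sequence: 16 steps, from 3-methoxyphenol 1 through 7, 12, 13, 14, 16, 21 and 25 to 26; step 15 is a side branch.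

**Steps most likely to fail**

1. Step 10 (twofold C–H insertion). A molecule that has formed one carbene still carries a second diazo group, so carbene–diazo coupling within or between molecules can compete with insertion. The di-ortho-substituted carbenes may also insert sluggishly, and the second insertion meets a substrate that is already chiral and may be mismatched. Fallback, one ring at a time, setting out from alcohol 11 and coming back at diacid 16: silylation (TBSCl, imidazole, DMF) gives silyl ether F1, and diazo transfer (p-ABSA, DBU) gives mono-diazo ester F2. Rh2(PTTL)4 (the enantiomer that gives the 2S product) in toluene at low temperature then closes ring B alone to cis ester F3, and AcOH-buffered TBAF frees alcohol F4. Mitsunobu coupling with phenol 7 gives ether F5. Diazo transfer on the ring-A acetate, during which DBU is expected to bring the ring-B ester to trans, gives diazo ester F6. A second rhodium-catalysed insertion, with the catalyst enantiomer again selected for 2S, closes ring A to the mixed cis/trans diester F7, which is taken through step 11 in place of 14 and converges on 16.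

2. Step 13 (twofold decarboxylative arylation). The hindered benzylic radicals at C3 and C3′ may dimerise, be reduced, or lose the C2 hydrogen to give the benzofuran faster than aryl-nickel captures them, and the arylzinc may attack the activated esters. Fallback, setting out from diacid 16 and bromide 18 (skipping step 12) and coming back at 21: metallaphotoredox decarboxylative arylation with Ir[dF(CF3)ppy]2(dtbbpy)PF6, NiCl2·glyme, 4,4′-di-tert-butyl-2,2′-bipyridine and Cs2CO3 in DMF under blue light. Here the radical is made by oxidation of the carboxylate and the aryl group enters by oxidative addition of 18, so no activated ester or organozinc is present; the same anti approach should give the trans rings.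

3. Step 17 (ninefold demethylation). The Lewis acid may hydrobrominate or oligomerise the electron-rich stilbene, cleavage may stop at partial ethers, and elimination from a ring-opened C2 cation would cost configurational integrity at C3. Fallback, setting out from octamethyl ether 21 and coming back at 26, so that BBr3 never meets the stilbene: BBr3 in CH2Cl2 gives octaphenol F8, and Ac2O/pyridine gives octaacetate F9. Iridium-catalysed borylation as in step 14 gives boronate F10. Commercial (E)-4-acetoxycinnamic acid with NBS and cat. LiOAc gives bromostyrene acetate F11. Suzuki coupling of F10 with F11 (Pd(dppf)Cl2, anhydrous K3PO4, dioxane) gives nonaacetate F12, and K2CO3 in degassed MeOH at rt removes all acetates to give 26.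

**Further compounds**

F1 | step 10 | methyl 2-{3-[(tert-butyldimethylsilyloxy)methyl]-2-[(2,4-dimethoxyphenyl)methoxy]-6-methoxyphenyl}acetate | COC(=O)Cc1c(OCc2ccc(OC)cc2OC)c(CO[Si](C)(C)C(C)(C)C)ccc1OC
F2 | step 10 | methyl 2-diazo-2-{3-[(tert-butyldimethylsilyloxy)methyl]-2-[(2,4-dimethoxyphenyl)methoxy]-6-methoxyphenyl}acetate | COC(=O)C(=[N+]=[N-])c1c(OCc2ccc(OC)cc2OC)c(CO[Si](C)(C)C(C)(C)C)ccc1OC
F3 | step 10 | methyl (2S,3R)-7-[(tert-butyldimethylsilyloxy)methyl]-2-(2,4-dimethoxyphenyl)-4-methoxy-2,3-dihydro-1-benzofuran-3-carboxylate | CC(C)(C)[Si](C)(C)OCc1ccc(OC)c2c1O[C@H](c1ccc(OC)cc1OC)[C@@H]2C(=O)OC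
F4 | step 10 | methyl (2S,3R)-2-(2,4-dimethoxyphenyl)-7-(hydroxymethyl)-4-methoxy-2,3-dihydro-1-benzofuran-3-carboxylate | OCc1ccc(OC)c2c1O[C@H](c1ccc(OC)cc1OC)[C@@H]2C(=O)OC
F5 | step 10 | methyl (2S,3R)-2-(2,4-dimethoxyphenyl)-4-methoxy-7-{[3-methoxy-2-(2-methoxy-2-oxoethyl)phenoxy]methyl}-2,3-dihydro-1-benzofuran-3-carboxylate | COC(=O)Cc1c(OC)cccc1OCc1ccc(OC)c2c1O[C@H](c1ccc(OC)cc1OC)[C@@H]2C(=O)OC
F6 | step 10 | methyl (2S,3S)-7-{[2-(1-diazo-2-methoxy-2-oxoethyl)-3-methoxyphenoxy]methyl}-2-(2,4-dimethoxyphenyl)-4-methoxy-2,3-dihydro-1-benzofuran-3-carboxylate | COC(=O)C(=[N+]=[N-])c1c(OC)cccc1OCc1ccc(OC)c2c1O[C@H](c1ccc(OC)cc1OC)[C@H]2C(=O)OC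
F7 | step 10 | dimethyl ester, cis in ring A and trans in ring B (2S,3R,2′S,3′S) | c1cc(OC)c2c(c1)O[C@H](c1ccc(OC)c3c1O[C@H](c1ccc(OC)cc1OC)[C@H]3C(=O)OC)[C@@H]2C(=O)OC
F0 | step 13 | none | none
F8 | step 17 | octaphenol core (2S,3S,2′S,3′S) | c1cc(O)c2c(c1)O[C@H](c1ccc(O)c3c1O[C@H](c1ccc(O)cc1O)[C@H]3c1cc(O)cc(O)c1)[C@H]2c1cc(O)cc(O)c1
F9 | step 17 | octaacetate of F8 | c1cc(OC(C)=O)c2c(c1)O[C@H](c1ccc(OC(C)=O)c3c1O[C@H](c1ccc(OC(C)=O)cc1OC(C)=O)[C@H]3c1cc(OC(C)=O)cc(OC(C)=O)c1)[C@H]2c1cc(OC(C)=O)cc(OC(C)=O)c1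
F10 | step 17 | ring-A C6 pinacol boronate of F9 | CC1(C)OB(OC1(C)C)c1cc(OC(C)=O)c2c(c1)O[C@H](c1ccc(OC(C)=O)c3c1O[C@H](c1ccc(OC(C)=O)cc1OC(C)=O)[C@H]3c1cc(OC(C)=O)cc(OC(C)=O)c1)[C@H]2c1cc(OC(C)=O)cc(OC(C)=O)c1
F11 | step 17 | 4-[(E)-2-bromoethenyl]phenyl acetate | CC(=O)Oc1ccc(/C=C/Br)cc1
F12 | step 17 | gnetumontanin B nonaacetate | CC(=O)Oc1ccc(/C=C/c2cc(OC(C)=O)c3c(c2)O[C@H](c2ccc(OC(C)=O)c4c2O[C@H](c2ccc(OC(C)=O)cc2OC(C)=O)[C@H]4c2cc(OC(C)=O)cc(OC(C)=O)c2)[C@H]3c2cc(OC(C)=O)cc(OC(C)=O)c2)cc1
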